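## Retrosynthetic overview
1. Ring D (20-membered) is opened at the secondary amine, between the propyl carbon and the nitrogen of the butyl half. This gives an open-chain amino aldehyde, closed last by macrocyclic reductive amination.
2. Both (Z)-enamides come from two Ando-type Z-selective HWE olefinations of one tricyclic keto dialdehyde. The free aromatic CHO reacts first and the neopentyl C9b-CHO second.
3. The keto dialdehyde comes from a 2-arylacrolein and Rawal's diene in one operation. An enantioselective Diels–Alder reaction builds ring C and sets C9b. HF then causes loss of Me2NH, desilylation and oxa-Michael closure, which builds ring B and sets C4a.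
4. The 2-arylacrolein comes from 3-bromo-4-hydroxybenzaldehyde by Suzuki isopropenylation, silylation and SeO2 oxidation.
5. Order of rings: A (bought), then C and B together, then D.

Assumption 1: the SMILES is read literally, with both enamide C=C bonds Z and a cis ring fusion, (4aR,9bS) in dibenzofuran numbering.
Assumption 2: the enantiomer of 1-naphthyl-TADDOL that gives the 9bS series can be assigned by a test reaction; both enantiomers are equally available.

## Route

Step 1
Reactants: 1 diphenyl phosphite; 2 tert-butyl bromoacetate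
Product: 4 2-(diphenoxyphosphoryl)acetic acid, via tert-butyl ester 3 (not isolated)
Conditions: Et3N, CH2Cl2, 0 °C → rt; aqueous wash; then TFA/CH2Cl2 (1:2), rt
Reagents that add atoms: none
Why: Michaelis–Becker-type P-alkylation of the phosphite by the α-bromo ester is followed by acidolysis of the tert-butyl ester, which spares the base-labile P–OPh groups that saponification would attack.

Step 2
Reactants: 4 2-(diphenoxyphosphoryl)acetic acid; 5 tert-butyl N-(4-aminobutyl)carbamate
Product: 6 tert-butyl N-{4-[2-(diphenoxyphosphoryl)acetamido]butyl}carbamate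
Conditions: DCC, HOBt (10 mol %), CH2Cl2, 0 °C → rt
Reagents that add atoms: none
Why: In this carbodiimide amide coupling the activated carboxyl group is attacked by the primary amine far faster than the phosphonate phenyl esters.

Step 3
Reactants: 4 2-(diphenoxyphosphoryl)acetic acid; 7 3,3-diethoxypropan-1-amine
Product: 8 diphenyl {2-[(3,3-diethoxypropyl)amino]-2-oxoethyl}phosphonate
Conditions: DCC, HOBt (10 mol %), CH2Cl2, 0 °C → rt
Reagents that add atoms: none
Why: This is the same carbodiimide amide coupling, and the acetal survives because the amine buffers the acid.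

Step 4
Reactants: 9 3-bromo-4-hydroxybenzaldehyde; 10 isopropenylboronic acid pinacol ester
Product: 11 4-hydroxy-3-(prop-1-en-2-yl)benzaldehyde
Conditions: PdCl2(dppf) (3 mol %), K2CO3, dioxane/H2O (4:1), 90 °C
Reagents that add atoms: none
Why: In this Suzuki–Miyaura coupling the formyl group keeps the C–Br bond reactive enough even with the phenol deprotonated.

Step 5
Reactants: 11 4-hydroxy-3-(prop-1-en-2-yl)benzaldehyde
Product: 12 4-(tert-butyldimethylsilyloxy)-3-(prop-1-en-2-yl)benzaldehyde
Conditions: TBSCl, imidazole, DMF, rt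
Reagents that add atoms: tert-butyldimethylsilyl chloride, CC(C)(C)[Si](C)(C)Cl
Why: O-silylation blocks the phenol, which would otherwise trap the later 2-arylacrolein as a lactol, and the silyl group is removed without an extra step in step 7.

Step 6
Reactants: 12 4-(tert-butyldimethylsilyloxy)-3-(prop-1-en-2-yl)benzaldehyde
Product: 13 4-(tert-butyldimethylsilyloxy)-3-(3-oxoprop-1-en-2-yl)benzaldehyde (a 2-arylacrolein, used at once)
Conditions: SeO2 (1.2 equiv), dioxane, 80 °C
Reagents that add atoms: selenium dioxide, O=[Se]=O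
Why: Riley allylic oxidation (ene reaction, then [2,3]-shift, then further oxidation) takes the only allylic CH3 of the α-methylstyrene unit to the enal and leaves ArCHO and ArOTBS untouched.

Step 7 (key step)
Reactants: 13 4-(tert-butyldimethylsilyloxy)-3-(3-oxoprop-1-en-2-yl)benzaldehyde; 14 Rawal's diene, (E)-3-(tert-butyldimethylsilyloxy)-N,N-dimethylbuta-1,3-dien-1-amine
Product: 17 (4aR,9bS)-3-oxo-1,2,3,4,4a,9b-hexahydrodibenzo[b,d]furan-8,9b-dicarbaldehyde, via endo cycloadduct 15 (not isolated), via enone phenol 16 (not isolated)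
Conditions: trans-2,2-dimethyl-α,α,α',α'-tetra(naphth-1-yl)-1,3-dioxolane-4,5-dimethanol (20 mol %, the enantiomer leading to the 9bS series being chosen by trial), 14 (1.05 equiv), toluene, −80 °C, 48 h; then 48% aq HF/MeCN (1:9), −80 °C → rt, 12 h; NaHCO3 work-up; recrystallise
Reagents that add atoms: none
Why: This hydrogen-bond-catalysed Diels–Alder reaction is known for 2-alkylacroleins and is extended here to a 2-arylacrolein; the TADDOL-bound enal is attacked on one face, which sets C9b and builds ring C faster than the deactivated ArCHO can undergo hetero-Diels–Alder reaction, and HF then unmasks the ketone, expels Me2NH and frees the phenol, whose 5-exo-trig oxa-Michael addition can only close cis, so C4a (R) follows from C9b and ring B forms in the same flask.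

Step 8
Reactants: 17 (4aR,9bS)-3-oxo-1,2,3,4,4a,9b-hexahydrodibenzo[b,d]furan-8,9b-dicarbaldehyde; 6 tert-butyl N-{4-[2-(diphenoxyphosphoryl)acetamido]butyl}carbamate; 8 diphenyl {2-[(3,3-diethoxypropyl)amino]-2-oxoethyl}phosphonate
Product: 19 bis-(Z)-enamide carrying (Z)-CH=CH-C(O)NH(CH2)2CH(OEt)2 at C9b and (Z)-CH=CH-C(O)NH(CH2)4NHBoc at C8 of the (4aR,9bS)-3-oxohexahydrodibenzofuran, via monoolefinated aldehyde 18 (not isolated)
Conditions: 6 (1.0 equiv), KOt-Bu (1.0 equiv), THF, −78 °C, add 17, −78 → −45 °C, 3 h; then the K salt of 8 (1.3 equiv, from KOt-Bu), −45 → 0 °C; NH4Cl; dark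
Reagents that add atoms: none
Why: In the Ando-type Horner–Wadsworth–Emmons olefination the electron-poor P(OPh)2 group makes oxaphosphetane collapse faster than equilibration and so gives (Z)-enamides; the anion of 6 reaches only the unhindered aromatic aldehyde in the cold, the neopentyl C9b aldehyde takes the anion of 8 on warming, and these weakly basic, ketone-inert anions leave the ketone, C4a and C9b unchanged (a retro-oxa-Michael step could only re-close to the same cis isomer).

Step 9
Reactants: 19 bis-(Z)-enamide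
Product: 22 target CNP0159470.1, the (Z,Z)-configured (4aR,9bS) macrocycle, via amino aldehyde 20 (not isolated), via macrocyclic imine 21 (not isolated)
Conditions: TFA/CH2Cl2/H2O (10:10:1), 0 °C, 1 h, dark; evaporate; Et3N, 4 Å MS, CH2Cl2 (1 mM), rt, 6 h; then NaBH(OAc)3, AcOH, 0 °C → rt
Reagents that add atoms: none
Why: Acidolysis frees the primary amine and the β-amido aldehyde, reversible imine formation at high dilution funnels the material into the 20-membered aldimine (the aldehyde is far better than the ring ketone), and reductive amination with NaBH(OAc)3 fixes the secondary amine without touching the ketone, the enamides or either stereocentre.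

## Compound list
1 | diphenyl phosphite | O=[PH](Oc1ccccc1)Oc1ccccc1 | starting material
2 | tert-butyl bromoacetate | CC(C)(C)OC(=O)CBr | starting material
3 | tert-butyl 2-(diphenoxyphosphoryl)acetate | CC(C)(C)OC(=O)CP(=O)(Oc1ccccc1)Oc1ccccc1 | intermediate
4 | 2-(diphenoxyphosphoryl)acetic acid | OC(=O)CP(=O)(Oc1ccccc1)Oc1ccccc1 | intermediate
5 | tert-butyl N-(4-aminobutyl)carbamate | CC(C)(C)OC(=O)NCCCCN | starting material
6 | tert-butyl N-{4-[2-(diphenoxyphosphoryl)acetamido]butyl}carbamate | CC(C)(C)OC(=O)NCCCCNC(=O)CP(=O)(Oc1ccccc1)Oc1ccccc1 | intermediate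
7 | 3,3-diethoxypropan-1-amine | CCOC(CCN)OCC | starting material
8 | diphenyl {2-[(3,3-diethoxypropyl)amino]-2-oxoethyl}phosphonate | CCOC(CCNC(=O)CP(=O)(Oc1ccccc1)Oc1ccccc1)OCC | intermediate
9 | 3-bromo-4-hydroxybenzaldehyde | O=Cc1ccc(O)c(Br)c1 | starting material
10 | isopropenylboronic acid pinacol ester | CC(=C)B1OC(C)(C)C(C)(C)O1 | starting material
11 | 4-hydroxy-3-(prop-1-en-2-yl)benzaldehyde | CC(=C)c1cc(C=O)ccc1O | intermediate
12 | 4-(tert-butyldimethylsilyloxy)-3-(prop-1-en-2-yl)benzaldehyde | CC(=C)c1cc(C=O)ccc1O[Si](C)(C)C(C)(C)C | intermediate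
13 | 4-(tert-butyldimethylsilyloxy)-3-(3-oxoprop-1-en-2-yl)benzaldehyde | C=C(C=O)c1cc(C=O)ccc1O[Si](C)(C)C(C)(C)C | intermediate
14 | (E)-3-(tert-butyldimethylsilyloxy)-N,N-dimethylbuta-1,3-dien-1-amine (Rawal's diene) | CN(C)/C=C/C(=C)O[Si](C)(C)C(C)(C)C | starting material
15 | (1S,2S)-1-[2-(tert-butyldimethylsilyloxy)-5-formylphenyl]-4-(tert-butyldimethylsilyloxy)-2-(dimethylamino)cyclohex-3-ene-1-carbaldehyde (NMe2 cis to CHO) | CN(C)[C@H]1C=C(O[Si](C)(C)C(C)(C)C)CC[C@]1(C=O)c1cc(C=O)ccc1O[Si](C)(C)C(C)(C)C | intermediate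
16 | (1R)-1-(5-formyl-2-hydroxyphenyl)-4-oxocyclohex-2-ene-1-carbaldehyde | O=C1CC[C@](C=O)(c2cc(C=O)ccc2O)C=C1 | intermediate
17 | (4aR,9bS)-3-oxo-1,2,3,4,4a,9b-hexahydrodibenzo[b,d]furan-8,9b-dicarbaldehyde | O=C1CC[C@]2(C=O)c3cc(C=O)ccc3O[C@@H]2C1 | intermediate
18 | tert-butyl N-[4-[[(Z)-3-[(4aR,9bS)-9b-formyl-3-oxo-1,2,3,4,4a,9b-hexahydrodibenzofuran-8-yl]prop-2-enoyl]amino]butyl]carbamate | O=C1CC[C@]2(C=O)c3cc(/C=C\C(=O)NCCCCNC(=O)OC(C)(C)C)ccc3O[C@@H]2C1 | intermediate
19 | bis-(Z)-enamide: as 18, with (Z)-CH=CH-C(O)NHCH2CH2CH(OEt)2 at C9b in place of CHO | O=C1CC[C@]2(/C=C\C(=O)NCCC(OCC)OCC)c3cc(/C=C\C(=O)NCCCCNC(=O)OC(C)(C)C)ccc3O[C@@H]2C1 | intermediate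
20 | amino aldehyde: as 19, with free NH2 and free CHO (formed as the trifluoroacetate salt) | O=C1CC[C@]2(/C=C\C(=O)NCCC=O)c3cc(/C=C\C(=O)NCCCCN)ccc3O[C@@H]2C1 | intermediate
21 | 20-membered macrocyclic aldimine | O=C1CC[C@]23/C=C\C(=O)NCCC=NCCCCNC(=O)/C=C\c4ccc(c2c4)O[C@@H]3C1 | intermediate
22 | CNP0159470.1, (Z,Z), (4aR,9bS) | O=C1CC[C@]23/C=C\C(=O)NCCCNCCCCNC(=O)/C=C\c4ccc(c2c4)O[C@@H]3C1 | target

## Summary
Total step count: 9. Longest linear sequence: 6 (steps 4 to 9).

Three steps most likely to fail: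

**Step 7.** The 2-aryl group may lower the ee, or the diene may be lost to ArCHO. The fallback sets out from 13 and comes back at 17. It uses Lewis-acid instead of hydrogen-bond control, and an oxidation instead of a β-elimination to make the enone.
- Methyl vinyl ketone, TIPSOTf and Et3N give 2-(triisopropylsilyloxy)buta-1,3-diene F1.
- The cationic oxazaborolidinium catalyst is made from (R)-α,α-diphenylpyrrolidine-2-methanol, tri-o-tolylboroxine and Tf2NH (20 mol %, CH2Cl2, −78 °C; the enantiomer is chosen for the 9bS series). It joins F1 and 13 to the para adduct (1R)-1-[2-(tert-butyldimethylsilyloxy)-5-formylphenyl]-4-(triisopropylsilyloxy)cyclohex-3-ene-1-carbaldehyde F2, whose regiodefined silyl enol ether holds the chirality.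
- Saegusa–Ito oxidation with Pd(OAc)2 in MeCN gives (1R)-1-[2-(tert-butyldimethylsilyloxy)-5-formylphenyl]-4-oxocyclohex-2-ene-1-carbaldehyde F3.
- TBAF/AcOH frees the phenol, which closes through 16 to 17.

**Step 8.** The two aldehydes may not be told apart well enough, or Z control at the aryl arm may be poor. The fallback sets out from 17 and comes back at 19. It gives up kinetic Z control for the aryl arm.
- Diethylphosphonoacetic acid and 5 (DCC) give tert-butyl N-{4-[2-(diethoxyphosphoryl)acetamido]butyl}carbamate F4.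
- Under Masamune–Roush conditions (LiCl, i-Pr2NEt, MeCN, 0 °C) this sluggish reagent olefinates only the aromatic aldehyde of 17. The product is the (E)-cinnamamide aldehyde F5, which is isolated and purified.
- The potassium salt of 8 then turns the C9b aldehyde into the (Z)-enamide and gives the (E)-aryl, (Z)-C9b bis-enamide F6.
- Energy-transfer photoisomerisation (Ir(ppy)3, 450 nm, MeCN) excites only the styrene-type (E)-enamide and drives it to Z, which gives 19.

**Step 9.** Oligomers may form, or the amine may be captured by the ring ketone. The fallback sets out from 17 and comes back at 22. It closes ring D at the C9b-side C=C bond instead of at nitrogen, with the whole spermidine chain already in place.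
- Spermidine and aqueous formaldehyde give 1-(4-aminobutyl)hexahydropyrimidine F7.
- The primary amine of F7 is acylated with 4 (DCC, 0 °C) to the phosphonoacetamide F8.
- The potassium salt of F8 olefinates the aromatic aldehyde of 17 at −78 °C to the (Z)-cinnamamide aldehyde F9.
- The ring NH of F9 is acylated with 4 (DCC) to the phosphonate aldehyde F10.
- NaI/DBU in THF (1 mM, 0 °C) brings about the Z-selective intramolecular HWE reaction and gives the methylene-bridged macrocycle F11.
- Malonic acid/pyridine in EtOH (60 °C) takes out the aminal CH2 and gives 22.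

## Further compounds
F1 | step 7 | 2-(triisopropylsilyloxy)buta-1,3-diene | C=CC(=C)O[Si](C(C)C)(C(C)C)C(C)C
F2 | step 7 | (1R)-1-[2-(tert-butyldimethylsilyloxy)-5-formylphenyl]-4-(triisopropylsilyloxy)cyclohex-3-ene-1-carbaldehyde | CC(C)[Si](OC1=CC[C@@](C=O)(c2cc(C=O)ccc2O[Si](C)(C)C(C)(C)C)CC1)(C(C)C)C(C)C
F3 | step 7 | (1R)-1-[2-(tert-butyldimethylsilyloxy)-5-formylphenyl]-4-oxocyclohex-2-ene-1-carbaldehyde | O=C1CC[C@](C=O)(c2cc(C=O)ccc2O[Si](C)(C)C(C)(C)C)C=C1
F4 | step 8 | tert-butyl N-{4-[2-(diethoxyphosphoryl)acetamido]butyl}carbamate | CCOP(=O)(CC(=O)NCCCCNC(=O)OC(C)(C)C)OCC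
F5 | step 8 | (E)-cinnamamide aldehyde, the (E) isomer of 18 | O=C1CC[C@]2(C=O)c3cc(/C=C/C(=O)NCCCCNC(=O)OC(C)(C)C)ccc3O[C@@H]2C1
F6 | step 8 | (E)-aryl, (Z)-C9b bis-enamide, an isomer of 19 | O=C1CC[C@]2(/C=C\C(=O)NCCC(OCC)OCC)c3cc(/C=C/C(=O)NCCCCNC(=O)OC(C)(C)C)ccc3O[C@@H]2C1
F7 | step 9 | 1-(4-aminobutyl)hexahydropyrimidine | NCCCCN1CCCNC1
F8 | step 9 | 2-(diphenoxyphosphoryl)-N-[4-(hexahydropyrimidin-1-yl)butyl]acetamide | O=C(CP(=O)(Oc1ccccc1)Oc1ccccc1)NCCCCN1CCCNC1
F9 | step 9 | (Z)-cinnamamide aldehyde with a hexahydropyrimidine end group | O=C1CC[C@]2(C=O)c3cc(/C=C\C(=O)NCCCCN4CCCNC4)ccc3O[C@@H]2C1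
F10 | step 9 | phosphonate aldehyde, F9 N-acylated with 4 | O=C1CC[C@]2(C=O)c3cc(/C=C\C(=O)NCCCCN4CCCN(C4)C(=O)CP(=O)(Oc5ccccc5)Oc5ccccc5)ccc3O[C@@H]2C1
F11 | step 9 | methylene-bridged (Z,Z) macrocycle | O=C1CC[C@]23/C=C\C(=O)N4CCCN(C4)CCCCNC(=O)/C=C\c5ccc(c2c5)O[C@@H]3C1
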